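## Structural features

The target is a 3,3''-biflavanone in which two 2-(4-hydroxyphenyl)chroman-4-one units are joined by a single sp3–sp3 bond between C3 and C3''. One unit carries a resorcinol-type ring A (7-OH) and the other a phloroglucinol-type ring A (5''-OH and 7''-OH), so the halves differ only by the hydroxyl at C5''. The stereocentres C2, C3, C3'' and C2'' stand in a row; the SMILES reads as (2S,3R,2''S,3''R) with both pyranone rings 2,3-trans, so the core without the ring A oxygens would be C2-symmetric. C3 and C3'' are α to ketones and can epimerise, and C2–O1 and C2''–O1'' are benzylic ethers β to those ketones, so base can open the rings by retro-oxa-Michael reaction and erase C2. The real difficulty is to make the crowded C3–C3'' bond with control of four contiguous centres and then to tell two nearly identical halves apart. The key step exploits the fact that each ring A is fused to its pyranone across C4a–C8a, which is the C5=C6 enone bond of a 2-aryl-2,3-dihydropyran-4-one. C8a is the electrophilic β-carbon and C4a the α-carbon, so a four-carbon oxygenated diene laid across this bond supplies C5–C8 with oxygen at C7, and also at C5'' when its terminus is at the carboxyl level.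

## Logic of the disconnections

**16 to 15.** The two aryl O–CH2Ph bonds on ring B are cut. These phenols must be masked through enolate, bromination, silyl triflate and base stages. A benzyl ether is chosen over an acetal-type ether because a silyl triflate would ionise the acetal and the silyloxydienes would be alkylated by it. Neutral hydrogenolysis then exposes the target without acid or base at C2 and C3. The demand is that hydrogenolysis spares the benzylic C2–O1 bonds and the ketones.

**15 to 7, 2 and 10.** C4a–C5 and C8–C8a are cut in one half, C4a''–C5'' and C8''–C8a'' in the other. Both rings A sit on the former enone bond, so removing them turns an unsymmetrical biflavanone into a C2-symmetric bis-bromoenone and moves the difference between the halves into the reagent. Eight ring carbons and three oxygens are removed, and no stereocentre is touched. The forward step must deliver the diene CH2 terminus to the β-carbon and keep O1 on C8a. This means HBr has to leave before the ring is closed, for the reason given in step 6. It must also stop the first diene at mono-addition, which is statistical.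

**7 to 6.** The two C5–Br bonds are cut. Bromine activates the enone and carries the oxidation level needed to return C8a to sp2 after C–C bond formation. It is put on last because a vinyl bromide would not survive the amide base and copper oxidant that make 6. The demand is bromination at the enol ether carbon only, not on the benzyloxyphenyl rings and not at C3.

**6 to two molecules of 4.** The central C3–C3' bond is cut. It joins two identical α-carbonyl carbons, so it is the retron of an oxidative enolate dimerisation that consumes two molecules of 4 for each molecule of 6. The molecule is halved and four stereocentres reduce to one, because C3 follows C2. The forward step needs an enolate that does not expel O1, bond formation anti to the C2 aryl group, and 4 in high enantiopurity.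

**4 to 1 and 2.** C2–C3 and O1–C6 of the pyranone are cut, the hetero-Diels–Alder retron. Both components are commercial and 2 is used again in the key step. The demand is facial control on an electron-rich aromatic aldehyde.

**10 to 9 to 8.** Two O–Si bonds are cut in turn. The forward steps are standard enol silylations, and the only demand is exclusion of moisture.

## Other disconnections considered

Alternative 1: The cut is the arene bond C4a''–C8a'' of the phloroglucinol ring (the two ortho positions are equivalent in the product). In the forward step Mg(OMe)2 opens the lactone of the 4-hydroxy-2-pyranone A1, and the C4a'' methylene then acylates the liberated ester carbonyl in a Claisen closure to give the trihydroxyphenyl ketone A2.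

- In its favour: the two halves are different from the start, so there is no statistical step, and on this point it is better than the chosen plan. The ring-forming event has direct precedent in acylphloroglucinol synthesis, which is also better than a key step that has to be labelled new. The closure cannot give a regioisomer.
- Against it here: only one ring A is made this way, so the resorcinol flavanone half is carried from the beginning. A1 must hold C2, C3, C3'' and the silyloxy carbinol centre in an open chain, where C3'' is α to a ketone and the silyloxy group is β to it, so the basic cyclisation invites β-elimination and epimerisation. The competing aldol-type folding onto a ketone is not blocked. After A2 the second pyranone must still be closed at O1''–C2'' with inversion, since A2 carries the carbinol carbon in the configuration opposite to C2'' of the target. That carbon is a 4-alkoxybenzylic position and prone to ionisation.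
- Comparison: the mechanism is close to the phloroglucinol half of the chosen key step, where the same Claisen mode is used but O1 already ties C8a'' into the pyranone. The alternative is free of the bromine and oxidation-level problem. It is expected to be clearly longer, with three kinds of protecting group.

Alternative 2: The cuts are the aryl ketone bonds C4–C4a and C4''–C4a''. In the forward step trifluoroacetic anhydride activates both carboxyl groups of the diacid A3, and each acyl group attacks the ortho position of the aryl ether on the neighbouring benzylic carbon to give A4.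

- In its favour: both rings A are bought, not built. Intramolecular Friedel–Crafts acylation of 3-aryloxypropanoic acids to chroman-4-ones is an established reaction, so on precedent for the ring-forming step it is better than the chosen plan. Both pyranones close in one operation, which is equal to the chosen plan.
- Against it here: the resorcinol-derived ether has two different ortho positions, and acylation between the two oxygens would misplace the oxygen at C5. The two activated carboxyl groups of A3 can react with each other before they acylate the arenes, so the second acylation needs renewed activation. The strongly acidic medium can ionise the benzylic aryl ether bonds at C2 and C2''. Above all, the difficulty moves into A3, which has four contiguous acyclic stereocentres and two different aryloxy groups. Introducing those two groups is either statistical again or costs extra differentiation steps.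
- Comparison: stereocontrol is harder than in the chosen plan, where the ring sets C3 from C2. The route is expected to be longer, and deprotection needs two operations (acetate and benzyl) against one.

Alternative 3: The cuts are O1–C2 and O1''–C2''. In the forward step a quinine- or quinidine-derived amine–thiourea catalyst (the one matched to the required configuration at C2 and C2'') activates enone and phenol in the bis-chalcone A5 for two 6-endo-trig oxa-Michael additions that give A6, with C3 and C3'' set by protonation.

- In its favour: it follows the chalcone-to-flavanone relationship. A5 is achiral and all four stereocentres would arise in one catalytic operation, so on stereocentres set per step it is better than the chosen plan. Both rings A are bought, and on paper the step count is at least equal.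
- Against it here: each acceptor in A5 is an α-substituted chalcone inside a cross-conjugated 2,3-diaroylbutadiene, hindered at the β-carbon and twisted out of conjugation. Reversibility of the oxa-Michael addition threatens the enantiopurity. Two independent events with imperfect selectivity would erode the diastereomeric purity in the meso-type and cis sense. The relative sense of the halves rests on the catalyst alone, whereas the chosen plan fixes it by dimerising one enantiomer. Making A5 requires two different aroyl groups on one four-carbon chain and a twofold benzylidenation that competes with furan formation. A6 carries five acetal ethers whose removal exposes the product to acid.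
- Comparison: this is the shortest alternative and the most attractive in concept, but the decisive step is the least secured in selectivity.

Key step: step 6

Assumptions and remarks on the chemistry:

- The (S,S)-configured chromium complex is assumed to give the (S)-pyranone; if the sense is opposite for this aldehyde, the antipodal complex is used with no other change. Here salen is the N,N'-bis(3,5-di-tert-butylsalicylidene)cyclohexane-1,2-diamine dianion.
- The 2,3-trans arrangement in each pyranone ring is assumed to be the thermodynamically preferred one, so any C3 epimer can be equilibrated with a mild amine base.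
- Flavanone numbering is used, unprimed for the 7-hydroxy half and doubly primed for the 5,7-dihydroxy half. In 4 to 7 and 11 to 13 the pyranone carbons C5 and C6 are the later C4a and C8a.
- The bis-bromoenone 7 and the annulation product 15 carry the configuration of the target. The ring B phenols are carried as benzyl ethers, and the key step is run in the order addition, loss of HBr, ring closure.

## Route

Step 1
Reactants: 1 4-(benzyloxy)benzaldehyde; 2 (E)-1-methoxy-3-(trimethylsilyloxy)buta-1,3-diene
Product: 4 (S)-2-[4-(benzyloxy)phenyl]-2,3-dihydro-4H-pyran-4-one, via silyl enol ether cycloadduct 3 (not isolated)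
Conditions: (S,S)-(salen)CrBF4 (2 mol%; trivalent chromium; from (salen)CrCl and AgBF4), 4 Å MS, t-BuOMe, −30 °C; then CF3CO2H (cat.), CH2Cl2, 0 °C
Reagents that add atoms: none
Why: Catalytic asymmetric hetero-Diels–Alder reaction: the chiral chromium Lewis acid binds the aldehyde and exposes one carbonyl face to the diene, which sets C2; acid then releases methanol and the silyl group from the cycloadduct to give the enone. The benzyl ether is inert to both stages.

Step 2
Reactants: 4 (S)-2-[4-(benzyloxy)phenyl]-2,3-dihydro-4H-pyran-4-one (first molecule); 4 (S)-2-[4-(benzyloxy)phenyl]-2,3-dihydro-4H-pyran-4-one (second molecule)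
Product: 6 (2S,2'S,3R,3'R)-2,2'-bis[4-(benzyloxy)phenyl]-2,2',3,3'-tetrahydro-4H,4'H-[3,3'-bipyran]-4,4'-dione, via lithium dienolate 5 (not isolated)
Conditions: LiN(iPr)2 (1.05 equiv per ketone), THF, −78 °C; then CuCl2 (1.1 equiv per enolate), DMF, −78 → 0 °C
Reagents that add atoms: none
Why: Oxidative homodimerisation of a ketone lithium enolate by divalent copper: two molecules of 4 are deprotonated at C3, the only sp3 α-position, and the two enolates are joined at C3 with loss of one electron each; at −78 °C the enolate is not expected to expel O1. Each new bond should form anti to the neighbouring C2 aryl group (2,3-trans), so two (S)-units can give only the C2-symmetric dimer. Any minor enantiomer is consumed mainly in the separable meso-type diastereomer, which should raise the enantiopurity of 6.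

Step 3
Reactants: 6 (2S,2'S,3R,3'R)-2,2'-bis[4-(benzyloxy)phenyl]-2,2',3,3'-tetrahydro-4H,4'H-[3,3'-bipyran]-4,4'-dione
Product: 7 (2S,2'S,3R,3'R)-2,2'-bis[4-(benzyloxy)phenyl]-5,5'-dibromo-2,2',3,3'-tetrahydro-4H,4'H-[3,3'-bipyran]-4,4'-dione
Conditions: N-bromosuccinimide (2.1 equiv), CH2Cl2, 0 °C, dark
Reagents that add atoms: N-bromosuccinimide, O=C1CCC(=O)N1Br
Why: Electrophilic α-bromination of a β-alkoxy enone, once on each ring: C5 is the nucleophilic enol ether carbon, the oxocarbenium ion loses H5 to the succinimide anion and the enone is restored. No acid is set free, so C3 is not enolised, and the enol ether is far more reactive than the benzyloxyphenyl rings.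

Step 4
Reactants: 8 methyl acetoacetate
Product: 9 methyl 3-(trimethylsilyloxy)but-2-enoate (E/Z mixture)
Conditions: Me3SiCl, Et3N, hexane, rt
Reagents that add atoms: chlorotrimethylsilane, C[Si](C)(C)Cl
Why: O-Silylation of the enol of a β-keto ester under amine base; the double bond geometry is of no consequence.

Step 5
Reactants: 9 methyl 3-(trimethylsilyloxy)but-2-enoate
Product: 10 1-methoxy-1,3-bis(trimethylsilyloxy)buta-1,3-diene
Conditions: LiN(iPr)2, THF, −78 °C; then Me3SiCl, −78 °C → rt; distilled
Reagents that add atoms: chlorotrimethylsilane, C[Si](C)(C)Cl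
Why: γ-Deprotonation of the β-silyloxy enoate gives the extended ester enolate, which is silylated on oxygen to the ketene silyl acetal. The diene is moisture-sensitive and is used freshly distilled.

Step 6
Reactants: 7 (2S,2'S,3R,3'R)-2,2'-bis[4-(benzyloxy)phenyl]-5,5'-dibromo-2,2',3,3'-tetrahydro-4H,4'H-[3,3'-bipyran]-4,4'-dione; 10 1-methoxy-1,3-bis(trimethylsilyloxy)buta-1,3-diene; 2 (E)-1-methoxy-3-(trimethylsilyloxy)buta-1,3-diene
Product: 15 (2S,2'S,3R,3'R)-2,2'-bis[4-(benzyloxy)phenyl]-5,7,7'-trihydroxy-[3,3'-bichromane]-4,4'-dione, via mono-Michael adduct 11 (not isolated), via bis-Michael adduct 12 (not isolated), via bis-pyranone keto ester 13 (not isolated), via half-aromatised chromanone 14 (not isolated)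
Conditions: 10 (1.0 equiv, slow addition), Me3SiOTf (0.2 equiv), CH2Cl2, −78 °C; then 2 (2.5 equiv), −78 → −40 °C; then MeOH (5 equiv), DBU (3 equiv), 0 °C → rt; then Mg(OMe)2, MeOH, rt → 40 °C; 1 M HCl work-up
Reagents that add atoms: none
Why: Proposed new method: each ring A is built as a stepwise formal [4+2] annulation on the bromoenone, the closest known reaction type being the Diels–Alder addition and aromatisation of α-halo enones and haloquinones with these silyloxydienes. First, Me3SiOTf turns the enone into a silyloxy oxocarbenium ion and the CH2 terminus of the diene adds to the β-carbon C8a (Mukaiyama–Michael addition, the established mode of 2,3-dihydropyran-4-ones), with one equivalent of 10 and then with 2 on the remaining ring. Second, methanol frees the α-bromo ketones and DBU removes HBr, which returns C4a=C8a to the enol ether level with the new C8 chain in place; this order is deliberate, because a ring closed before loss of HBr would hold Br on C4a and H on C8a cis on the ring fusion (no anti elimination) and would leave O1 on an sp3 carbon from which it is expelled in preference. Third, the ring closes at C4a–C5 from the extended enolate formed by deprotonation at C8: by 6-endo addition to the β-methoxyenone carbon and loss of methoxide for the resorcinol ring, and by 6-exo Claisen acylation on the methyl ester under Mg(OMe)2 for the phloroglucinol ring, the mode known for enolised triketo esters; enolisation then gives both arenes. No stereocentre is created, since the transient sp3 centres at C8a and C8a'' return to sp2, and C2, C3, C3'' and C2'' are not bonded to any reacting atom, so at most C3 and C3'' re-equilibrate to the preferred trans arrangement. Regiochemistry rests on polarity (diene CH2 to the β-carbon, oxygenated terminus to the α-carbon), and an aldol-type closure on C4 is excluded because it would place C4a=C8a at a bridgehead. The mixed pattern needs mono-addition of 10 to a substrate with two identical enones, which only stoichiometry can bias, so the two symmetric bis-annulation products are expected beside 15 and are removed by chromatography.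

Step 7
Reactants: 15 (2S,2'S,3R,3'R)-2,2'-bis[4-(benzyloxy)phenyl]-5,7,7'-trihydroxy-[3,3'-bichromane]-4,4'-dione
Product: 16 (2S,2'S,3R,3'R)-5,7,7'-trihydroxy-2,2'-bis(4-hydroxyphenyl)-[3,3'-bichromane]-4,4'-dione
Conditions: H2 (1 atm), Pd/C (10%), EtOAc–MeOH, rt
Reagents that add atoms: none
Why: Hydrogenolysis of the two aryl benzyl ethers on palladium under neutral conditions, so neither acid nor base reaches C2 or C3. The aryl ketones are deactivated by their oxygenated rings, and the C2–O1 bonds cleave much more slowly than aryl benzyl ethers if the reaction is stopped when 15 is consumed.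

## Compound list

1 | 4-(benzyloxy)benzaldehyde | O=Cc1ccc(OCc2ccccc2)cc1 | starting material
2 | (E)-1-methoxy-3-(trimethylsilyloxy)buta-1,3-diene | CO/C=C/C(=C)O[Si](C)(C)C | starting material
3 | (2S)-2-[4-(benzyloxy)phenyl]-6-methoxy-4-(trimethylsilyloxy)-3,6-dihydro-2H-pyran (mixture at C6) | COC1C=C(O[Si](C)(C)C)C[C@@H](c2ccc(OCc3ccccc3)cc2)O1 | intermediate (not isolated)
4 | (S)-2-[4-(benzyloxy)phenyl]-2,3-dihydro-4H-pyran-4-one | O=C1C=CO[C@H](c2ccc(OCc3ccccc3)cc2)C1 | intermediate
5 | lithium (S)-2-[4-(benzyloxy)phenyl]-2H-pyran-4-olate (C3 enolate of 4) | [Li]OC1=C[C@@H](c2ccc(OCc3ccccc3)cc2)OC=C1 | intermediate (not isolated)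
6 | (2S,2'S,3R,3'R)-2,2'-bis[4-(benzyloxy)phenyl]-2,2',3,3'-tetrahydro-4H,4'H-[3,3'-bipyran]-4,4'-dione | O=C1C=CO[C@H](c2ccc(OCc3ccccc3)cc2)[C@H]1[C@H]1C(=O)C=CO[C@@H]1c1ccc(OCc2ccccc2)cc1 | intermediate
7 | (2S,2'S,3R,3'R)-2,2'-bis[4-(benzyloxy)phenyl]-5,5'-dibromo-2,2',3,3'-tetrahydro-4H,4'H-[3,3'-bipyran]-4,4'-dione | O=C1C(Br)=CO[C@H](c2ccc(OCc3ccccc3)cc2)[C@H]1[C@H]1C(=O)C(Br)=CO[C@@H]1c1ccc(OCc2ccccc2)cc1 | intermediate
8 | methyl acetoacetate | COC(=O)CC(C)=O | starting material
9 | methyl 3-(trimethylsilyloxy)but-2-enoate (E/Z mixture) | COC(=O)C=C(C)O[Si](C)(C)C | intermediate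
10 | 1-methoxy-1,3-bis(trimethylsilyloxy)buta-1,3-diene | CO/C(O[Si](C)(C)C)=C\C(=C)O[Si](C)(C)C | intermediate
11 | mono-adduct: one ring of 7 unchanged; the other is the 4-(trimethylsilyloxy)-5-bromo enol ether carrying at C6 a 4-methoxy-4-oxo-2-(trimethylsilyloxy)but-2-enyl chain, drawn trans to the C2 aryl group | O=C1C(Br)=CO[C@H](c2ccc(OCc3ccccc3)cc2)[C@H]1[C@H]1C(O[Si](C)(C)C)=C(Br)[C@@H](CC(O[Si](C)(C)C)=CC(=O)OC)O[C@@H]1c1ccc(OCc2ccccc2)cc1 | intermediate (not isolated)
12 | bis-adduct: both rings are 4-(trimethylsilyloxy)-5-bromo enol ethers; C6 of one carries an (E)-4-methoxy-2-oxobut-3-enyl chain, C6 of the other the chain of 11, both drawn trans to the C2 aryl groups | C[Si](C)(C)OC1=C(Br)[C@@H](CC(=O)/C=C/OC)O[C@H](c2ccc(OCc3ccccc3)cc2)[C@H]1[C@H]1C(O[Si](C)(C)C)=C(Br)[C@@H](CC(O[Si](C)(C)C)=CC(=O)OC)O[C@@H]1c1ccc(OCc2ccccc2)cc1 | intermediate (not isolated)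
13 | (2S,2'S,3R,3'R)-2,2'-bis[4-(benzyloxy)phenyl]-6-[(E)-4-methoxy-2-oxobut-3-enyl]-6'-(4-methoxy-2,4-dioxobutyl)-2,2',3,3'-tetrahydro-4H,4'H-[3,3'-bipyran]-4,4'-dione | O=C1C=C(CC(=O)/C=C/OC)O[C@H](c2ccc(OCc3ccccc3)cc2)[C@H]1[C@H]1C(=O)C=C(CC(=O)CC(=O)OC)O[C@@H]1c1ccc(OCc2ccccc2)cc1 | intermediate (not isolated)
14 | (2S,3R)-2-[4-(benzyloxy)phenyl]-7-hydroxychroman-4-one joined at C3 to C3 of (2S,3R)-2-[4-(benzyloxy)phenyl]-6-(4-methoxy-2,4-dioxobutyl)-2,3-dihydro-4H-pyran-4-one | O=C1c2ccc(O)cc2O[C@H](c2ccc(OCc3ccccc3)cc2)[C@H]1[C@H]1C(=O)C=C(CC(=O)CC(=O)OC)O[C@@H]1c1ccc(OCc2ccccc2)cc1 | intermediate (not isolated)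
15 | (2S,2'S,3R,3'R)-2,2'-bis[4-(benzyloxy)phenyl]-5,7,7'-trihydroxy-[3,3'-bichromane]-4,4'-dione | O=C1c2ccc(O)cc2O[C@H](c2ccc(OCc3ccccc3)cc2)[C@H]1[C@H]1C(=O)c2c(O)cc(O)cc2O[C@@H]1c1ccc(OCc2ccccc2)cc1 | intermediate
16 | (2S,2'S,3R,3'R)-5,7,7'-trihydroxy-2,2'-bis(4-hydroxyphenyl)-[3,3'-bichromane]-4,4'-dione, that is (2S,3R,2''S,3''R) in flavanone numbering | O=C1c2ccc(O)cc2O[C@H](c2ccc(O)cc2)[C@H]1[C@H]1C(=O)c2c(O)cc(O)cc2O[C@@H]1c1ccc(O)cc1 | target

## Step count and least certain steps

Total: 7 steps. Longest linear sequence: 5 steps (steps 1, 2, 3, 6 and 7); the diene branch (steps 4 and 5) joins at step 6.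

**Step 6 (key step, proposed new method).**

- What may go wrong: premature ring closure of the silyl enol ether onto the activated side chain before HBr is lost, after which aromatisation is possible only by β-elimination of the pyranone oxygen, that is by ring opening. The base stages can also open the pyranone by retro-oxa-Michael reaction at C2, and methoxide can attack the α-bromo ketone before elimination. Independently of this, the partition between mono- and bis-addition of 10 is statistical, so at best about half of 7 can end in the mixed product. Stopping the first addition early, isolating the mono-adduct and recycling 7 would raise the efficiency but not remove the limit.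
- Fallback, known chemistry, from 1 and rejoining the route at 16: the rings A are bought instead of built.
  - Claisen–Schmidt condensation of 1 with 1-[4-(benzyloxy)-2-hydroxyphenyl]ethanone (KOH, EtOH) gives (E)-1-[4-(benzyloxy)-2-hydroxyphenyl]-3-[4-(benzyloxy)phenyl]prop-2-en-1-one F1. With 1-[2,4-bis(benzyloxy)-6-hydroxyphenyl]ethanone it gives (E)-1-[2,4-bis(benzyloxy)-6-hydroxyphenyl]-3-[4-(benzyloxy)phenyl]prop-2-en-1-one F2.
  - Each chalcone is cyclised by intramolecular oxa-Michael addition (NaOAc, EtOH, reflux). The (S)-enantiomers (S)-7-(benzyloxy)-2-[4-(benzyloxy)phenyl]chroman-4-one F3 and (S)-5,7-bis(benzyloxy)-2-[4-(benzyloxy)phenyl]chroman-4-one F4 are secured by kinetic resolution through asymmetric transfer hydrogenation of the unwanted enantiomer (RuCl(p-cymene)(TsDPEN), divalent ruthenium, HCO2H–Et3N) or by chromatography on a chiral phase.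
  - The lithium enolates (LiN(SiMe3)2, THF, −78 °C) are attached one after the other to iPr2SiCl2 to give the unsymmetrical diisopropylsilyl bis-enol ether F5. Oxidation with (NH4)2Ce(NO3)6 (tetravalent cerium) and NaHCO3 in MeCN at −10 °C couples C3 with C3'' inside the tether, each anti to its C2 aryl group and without statistical partition. This gives the pentabenzyl ether (2S,2'S,3R,3'R)-5,7,7'-tris(benzyloxy)-2,2'-bis[4-(benzyloxy)phenyl]-[3,3'-bichromane]-4,4'-dione F6.
  - Hydrogenolysis as in step 7 gives 16.

**Step 2.**

- What may go wrong: ring opening of the enolate by β-elimination of O1 on warming, or low conversion in the copper oxidation with O–C coupling and reduced diastereoselectivity, because the radical-type coupling is only moderately organised.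
- Fallback, from 4 and rejoining at 6: two equivalents of the lithium enolate of 4 are bound to iPr2SiCl2 to give the symmetrical diisopropylsilyl bis-enol ether F7. Its oxidation with (NH4)2Ce(NO3)6 (tetravalent cerium) and NaHCO3 in MeCN at −10 °C forms the C3–C3' bond intramolecularly and releases 6.

**Step 3.**

- What may go wrong: competing electrophilic bromination of the electron-rich benzyloxyphenyl rings, or over-bromination, if the enol ether carbon is slower than expected.
- Fallback, from 6 and rejoining at 15: α-iodination by nucleophile-catalysed addition–elimination (I2, pyridine, CH2Cl2), which does not touch arenes, gives (2S,2'S,3R,3'R)-2,2'-bis[4-(benzyloxy)phenyl]-5,5'-diiodo-2,2',3,3'-tetrahydro-4H,4'H-[3,3'-bipyran]-4,4'-dione F8. This compound enters step 6 in place of 7, with HI lost instead of HBr.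

**Step 7.**

- What may go wrong: over-reduction, meaning hydrogenolysis of the benzylic C2–O1 bonds with opening of the pyranone rings if the reaction runs on after debenzylation.
- Fallback, from 15 and rejoining at 16: Lewis acid dealkylation with BCl3 and pentamethylbenzene as cation scavenger in CH2Cl2 at −78 °C. No new compound arises (entry F0).

## Further compounds

F1 | step 6 | (E)-1-[4-(benzyloxy)-2-hydroxyphenyl]-3-[4-(benzyloxy)phenyl]prop-2-en-1-one | O=C(/C=C/c1ccc(OCc2ccccc2)cc1)c1ccc(OCc2ccccc2)cc1O
F2 | step 6 | (E)-1-[2,4-bis(benzyloxy)-6-hydroxyphenyl]-3-[4-(benzyloxy)phenyl]prop-2-en-1-one | O=C(/C=C/c1ccc(OCc2ccccc2)cc1)c1c(O)cc(OCc2ccccc2)cc1OCc1ccccc1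
F3 | step 6 | (S)-7-(benzyloxy)-2-[4-(benzyloxy)phenyl]chroman-4-one | O=C1C[C@@H](c2ccc(OCc3ccccc3)cc2)Oc2cc(OCc3ccccc3)ccc12
F4 | step 6 | (S)-5,7-bis(benzyloxy)-2-[4-(benzyloxy)phenyl]chroman-4-one | O=C1C[C@@H](c2ccc(OCc3ccccc3)cc2)Oc2cc(OCc3ccccc3)cc(OCc3ccccc3)c12
F5 | step 6 | diisopropylsilyl bis-enol ether of F3 and F4 | CC(C)[Si](OC1=C[C@@H](c2ccc(OCc3ccccc3)cc2)Oc2cc(OCc3ccccc3)ccc12)(OC1=C[C@@H](c2ccc(OCc3ccccc3)cc2)Oc2cc(OCc3ccccc3)cc(OCc3ccccc3)c12)C(C)C
F6 | step 6 | (2S,2'S,3R,3'R)-5,7,7'-tris(benzyloxy)-2,2'-bis[4-(benzyloxy)phenyl]-[3,3'-bichromane]-4,4'-dione | O=C1c2ccc(OCc3ccccc3)cc2O[C@H](c2ccc(OCc3ccccc3)cc2)[C@H]1[C@H]1C(=O)c2c(OCc3ccccc3)cc(OCc3ccccc3)cc2O[C@@H]1c1ccc(OCc2ccccc2)cc1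
F7 | step 2 | diisopropylsilyl bis-enol ether of two molecules of 4 | CC(C)[Si](OC1=C[C@@H](c2ccc(OCc3ccccc3)cc2)OC=C1)(OC1=C[C@@H](c2ccc(OCc3ccccc3)cc2)OC=C1)C(C)C
F8 | step 3 | (2S,2'S,3R,3'R)-2,2'-bis[4-(benzyloxy)phenyl]-5,5'-diiodo-2,2',3,3'-tetrahydro-4H,4'H-[3,3'-bipyran]-4,4'-dione | O=C1C(I)=CO[C@H](c2ccc(OCc3ccccc3)cc2)[C@H]1[C@H]1C(=O)C(I)=CO[C@@H]1c1ccc(OCc2ccccc2)cc1
F0 | step 7 | none | none
A1 | alternative 1 | 4-hydroxy-2H-pyran-2-one carrying at C6 the CH2–CO chain that bears the protected 7-oxygenated flavanone at C3'' and the silyloxybenzyl group | O=C1c2ccc(OCOC)cc2O[C@H](c2ccc(OCOC)cc2)[C@H]1[C@H]([C@@H](O[Si](C)(C)C(C)(C)C)c1ccc(OCOC)cc1)C(=O)Cc1cc(O)cc(=O)o1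
A2 | alternative 1 | corresponding 2,4,6-trihydroxyphenyl ketone | O=C1c2ccc(OCOC)cc2O[C@H](c2ccc(OCOC)cc2)[C@H]1[C@H]([C@@H](O[Si](C)(C)C(C)(C)C)c1ccc(OCOC)cc1)C(=O)c1c(O)cc(O)cc1O
A3 | alternative 2 | 2,3-bis(aryloxybenzyl)succinic acid with 3-(benzyloxy)phenoxy and 3,5-bis(benzyloxy)phenoxy groups and 4-acetoxyphenyl rings | O=C(O)[C@@H]([C@H](Oc1cccc(OCc2ccccc2)c1)c1ccc(OC(C)=O)cc1)[C@H]([C@H](Oc1cc(OCc2ccccc2)cc(OCc2ccccc2)c1)c1ccc(OC(C)=O)cc1)C(=O)O
A4 | alternative 2 | tribenzyl ether diacetate of the target | O=C1c2ccc(OCc3ccccc3)cc2O[C@H](c2ccc(OC(C)=O)cc2)[C@H]1[C@H]1C(=O)c2c(OCc3ccccc3)cc(OCc3ccccc3)cc2O[C@@H]1c1ccc(OC(C)=O)cc1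
A5 | alternative 3 | (2E,3E)-2,3-bis[4-(methoxymethoxy)benzylidene]-1-[2-hydroxy-4-(methoxymethoxy)phenyl]-4-[2-hydroxy-4,6-bis(methoxymethoxy)phenyl]butane-1,4-dione | COCOc1ccc(c(O)c1)C(=O)/C(=C/c1ccc(OCOC)cc1)C(=C/c1ccc(OCOC)cc1)\C(=O)c1c(O)cc(OCOC)cc1OCOC
A6 | alternative 3 | penta(methoxymethyl) ether of the target | O=C1c2ccc(OCOC)cc2O[C@H](c2ccc(OCOC)cc2)[C@H]1[C@H]1C(=O)c2c(OCOC)cc(OCOC)cc2O[C@@H]1c1ccc(OCOC)cc1
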